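**Strategy.** The route rests on closing the dihydropyran ring at C3–C4. Read backwards, the benzylic CH2 (C4) on ring A is a ketone and C2' of the prenyl chain is an ester carbonyl, so C4 and C2' flank C3 in a 1,4-dicarbonyl pattern. An enantioselective intramolecular Stetter reaction exploits this: the formyl carbon of a 2,4,6-trioxygenated benzaldehyde (future C4) adds as an acyl anion to the β-carbon (future C3) of an (E)-enoate hung on the O1–C2(CH3)2 ether. This forms the C3–C4 bond, the pyranone ring and the C3 stereocentre in one catalytic step. Ketone excision, prenyl construction and chalcone assembly follow.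

Key step: step 3

Remarks on the chemistry:
- Chroman numbering is used throughout (O1, C2, C3, C4, C4a, C5–C8, C8a; side chain C1'–C3'); ring A is the benzo ring.
- Assumption: the (5aS,10bR) antipode of the triazolium salt is taken to give the (3R) ketone 4; if the sense of induction is the opposite on this substrate, the (5aR,10bS) antipode is used.
- The descriptor at C3 alternates between R and S along the route only because substituent priorities change. The spatial arrangement set in step 3 is the same in every compound and is that of the (3S) target.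

Step 1
Reactants: 1 2-hydroxy-4,6-dimethoxybenzaldehyde
Product: 2 2,4-dimethoxy-6-[(2-methylbut-3-en-2-yl)oxy]benzaldehyde
Conditions: tert-butyl 2-methylbut-3-en-2-yl carbonate, Pd(PPh3)4 (3 mol%), 4 Å MS, THF, 0 °C → rt
Reagents that add atoms: tert-butyl 2-methylbut-3-en-2-yl carbonate, CC(C)(C)OC(=O)OC(C)(C)C=C
Why: Zerovalent palladium ionises the tertiary allylic carbonate with loss of CO2, the tert-butoxide deprotonates the phenol, and the phenoxide attacks the more substituted terminus of the 1,1-dimethylallyl palladium cation under kinetic control (Tsuji–Trost O-allylation, "reverse prenylation"), the aldehyde being inert.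

Step 2
Reactants: 2 2,4-dimethoxy-6-[(2-methylbut-3-en-2-yl)oxy]benzaldehyde
Product: 3 ethyl (2E)-4-(2-formyl-3,5-dimethoxyphenoxy)-4-methylpent-2-enoate
Conditions: ethyl acrylate (5 equiv), second-generation Hoveyda–Grubbs catalyst (5 mol%), CH2Cl2, 40 °C
Reagents that add atoms: ethyl acrylate, C=CC(=O)OCC
Why: Olefin cross-metathesis of a hindered monosubstituted alkene that cannot homodimerise with an excess of an electron-poor acrylate should be selective for the cross product and give the (E)-enoate, while the aldehyde and the tertiary aryl ether are tolerated and the temperature stays far below that of an aromatic Claisen rearrangement.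

Step 3
Reactants: 3 ethyl (2E)-4-(2-formyl-3,5-dimethoxyphenoxy)-4-methylpent-2-enoate
Product: 4 ethyl 2-[(3R)-5,7-dimethoxy-2,2-dimethyl-4-oxo-3,4-dihydro-2H-chromen-3-yl]acetate
Conditions: (5aS,10bR)-2-(pentafluorophenyl)-5a,10b-dihydro-4H,6H-indeno[2,1-b][1,2,4]triazolo[4,3-d][1,4]oxazin-2-ium tetrafluoroborate (20 mol%), KN(SiMe3)2 (18 mol%), toluene, 23 °C
Reagents that add atoms: none
Why: The carbene freed from the triazolium salt adds to the formyl group and, after proton transfer, gives the nucleophilic enaminol (Breslow intermediate), whose former aldehyde carbon (future C4) adds to the β-carbon of the enoate (future C3); proton transfer to the ester enolate and release of the carbene deliver the ketone. The closest known reaction type is the catalytic asymmetric intramolecular Stetter reaction of salicylaldehyde-derived 4-aryloxybut-2-enoates to 3-substituted chroman-4-ones. The pyranone ring closes in the 6-exo-trig mode. The C3 stereocentre is controlled by the catalyst: the fused indane wall blocks one face of the enaminol, and the (E)-geometry of the acceptor fixes which prochiral face of the β-carbon meets it. The step needs conjugate addition to win over benzoin-type dimerisation and over base-induced loss of configuration; the two ortho oxygen substituents hinder intermolecular attack on the aldehyde, the gem-dimethyl group favours ring closure and leaves no γ-hydrogen for elimination of the aryloxide, and base is kept below the azolium loading so that the α-stereocentre of 4 is not epimerised.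

Step 4
Reactants: 4 ethyl 2-[(3R)-5,7-dimethoxy-2,2-dimethyl-4-oxo-3,4-dihydro-2H-chromen-3-yl]acetate
Product: 5 ethyl 2-[(3R)-5-hydroxy-7-methoxy-2,2-dimethyl-4-oxo-3,4-dihydro-2H-chromen-3-yl]acetate
Conditions: BCl3 (1 M in CH2Cl2, 1.5 equiv), CH2Cl2, −78 → 0 °C; then H2O
Reagents that add atoms: none
Why: BCl3 chelates between the C4 carbonyl and the peri 5-methoxy oxygen and chloride removes only that methyl group (chelation-controlled ortho-demethylation of an aryl ketone), while the 7-methoxy group, the ester and the tertiary alkyl aryl ether lack this activation and the cold, base-free conditions should leave C3 untouched.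

Step 5
Reactants: 5 ethyl 2-[(3R)-5-hydroxy-7-methoxy-2,2-dimethyl-4-oxo-3,4-dihydro-2H-chromen-3-yl]acetate
Product: 8 ethyl 2-[(3R)-5-hydroxy-7-methoxy-2,2-dimethyl-3,4-dihydro-2H-chromen-3-yl]acetate, via aryl ethyl carbonate 6 (not isolated), via ortho-quinone methide 7 (not isolated)
Conditions: ClCO2Et, Et3N, THF, 0 °C; then NaBH4, H2O–THF, 0 °C → rt
Reagents that add atoms: none
Why: After O-acylation of the phenol to 6, borohydride reduction of the ketone triggers transfer of the ethoxycarbonyl group to the new benzylic oxygen, expulsion of ethyl carbonate by the phenoxide to give 7, and conjugate hydride addition to C4 (reductive deoxygenation of an ortho-hydroxyaryl ketone via an ortho-quinone methide), with C3 not involved and the ester inert to NaBH4 at this temperature.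

Step 6
Reactants: 8 ethyl 2-[(3R)-5-hydroxy-7-methoxy-2,2-dimethyl-3,4-dihydro-2H-chromen-3-yl]acetate
Product: 9 ethyl 2-[(3R)-7-methoxy-5-(methoxymethoxy)-2,2-dimethyl-3,4-dihydro-2H-chromen-3-yl]acetate
Conditions: MOMCl, i-Pr2NEt, CH2Cl2, 0 °C → rt
Reagents that add atoms: chloromethyl methyl ether (MOMCl), COCCl
Why: Williamson-type O-alkylation of the now unchelated phenol with the reactive α-chloro ether installs a MOM ether that is stable to hydride and organolithium reagents and later serves as the directing group for metalation.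

Step 7
Reactants: 9 ethyl 2-[(3R)-7-methoxy-5-(methoxymethoxy)-2,2-dimethyl-3,4-dihydro-2H-chromen-3-yl]acetate
Product: 10 2-[(3R)-7-methoxy-5-(methoxymethoxy)-2,2-dimethyl-3,4-dihydro-2H-chromen-3-yl]acetaldehyde
Conditions: i-Bu2AlH (1.1 equiv), CH2Cl2, −78 °C; then MeOH, aq. potassium sodium tartrate
Reagents that add atoms: none
Why: At −78 °C i-Bu2AlH adds once to the ester and the tetrahedral aluminium hemiacetal survives until work-up, so partial reduction should stop at the aldehyde, and C3 is β to the new carbonyl group and cannot epimerise.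

Step 8
Reactants: 10 2-[(3R)-7-methoxy-5-(methoxymethoxy)-2,2-dimethyl-3,4-dihydro-2H-chromen-3-yl]acetaldehyde
Product: 11 (3S)-7-methoxy-5-(methoxymethoxy)-2,2-dimethyl-3-(3-methylbut-2-en-1-yl)-3,4-dihydro-2H-chromene
Conditions: i-PrPPh3I, n-BuLi, THF, 0 °C; then 10, −78 °C → rt
Reagents that add atoms: isopropyltriphenylphosphonium iodide, CC(C)[P+](c1ccccc1)(c1ccccc1)c1ccccc1.[I-]
Why: Wittig olefination with the unstabilised isopropylidene ylide turns the aldehyde carbon into C2' of the prenyl group, and no alkene geometry arises because the ylide carbon carries two methyl groups.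

Step 9
Reactants: 11 (3S)-7-methoxy-5-(methoxymethoxy)-2,2-dimethyl-3-(3-methylbut-2-en-1-yl)-3,4-dihydro-2H-chromene
Product: 13 1-[(3S)-7-methoxy-5-(methoxymethoxy)-2,2-dimethyl-3-(3-methylbut-2-en-1-yl)-3,4-dihydro-2H-chromen-6-yl]ethan-1-one, via aryllithium 12 (not isolated)
Conditions: n-BuLi, TMEDA, THF, 0 °C; then MeC(O)N(OMe)Me, −78 → 0 °C; then H2O
Reagents that add atoms: N-methoxy-N-methylacetamide, CC(=O)N(C)OC
Why: Directed ortho-metalation: the chelating MOM ether together with the 7-methoxy group should direct lithiation to C6, the position between them, in preference to C8 next to the hindered ring oxygen, and the aryllithium is acylated once by the Weinreb amide, whose chelated tetrahedral adduct survives until work-up.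

Step 10
Reactants: 14 2,4-dihydroxybenzaldehyde
Product: 15 2,4-bis(methoxymethoxy)benzaldehyde
Conditions: NaH, MOMCl, DMF, 0 °C → rt
Reagents that add atoms: chloromethyl methyl ether (MOMCl), COCCl
Why: Double Williamson etherification of the bis-phenoxide, NaH being used because the 2-hydroxy group is hydrogen-bonded to the aldehyde and weakly nucleophilic.

Step 11
Reactants: 13 1-[(3S)-7-methoxy-5-(methoxymethoxy)-2,2-dimethyl-3-(3-methylbut-2-en-1-yl)-3,4-dihydro-2H-chromen-6-yl]ethan-1-one; 15 2,4-bis(methoxymethoxy)benzaldehyde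
Product: 16 (2E)-3-[2,4-bis(methoxymethoxy)phenyl]-1-[(3S)-7-methoxy-5-(methoxymethoxy)-2,2-dimethyl-3-(3-methylbut-2-en-1-yl)-3,4-dihydro-2H-chromen-6-yl]prop-2-en-1-one
Conditions: KOH, EtOH–H2O, rt
Reagents that add atoms: none
Why: Claisen–Schmidt condensation: the methyl ketone is the only enolisable partner and the aldehyde cannot enolise, so crossed aldol addition and E1cB dehydration should give the (E)-enone, while the MOM ethers tolerate base and C3, which is not α to a carbonyl group, is not at risk.

Step 12
Reactants: 16 (2E)-3-[2,4-bis(methoxymethoxy)phenyl]-1-[(3S)-7-methoxy-5-(methoxymethoxy)-2,2-dimethyl-3-(3-methylbut-2-en-1-yl)-3,4-dihydro-2H-chromen-6-yl]prop-2-en-1-one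
Product: 17 (2E)-3-(2,4-dihydroxyphenyl)-1-[(3S)-5-hydroxy-7-methoxy-2,2-dimethyl-3-(3-methylbut-2-en-1-yl)-3,4-dihydro-2H-chromen-6-yl]prop-2-en-1-one
Conditions: HCl (1 M in MeOH), rt
Reagents that add atoms: none
Why: Acid-catalysed transacetalisation with methanol removes all three MOM ethers under mild conditions that are expected to spare the prenyl double bond, the tertiary aryl ether and the (E)-enone.

**Compound list**

1 | 2-hydroxy-4,6-dimethoxybenzaldehyde | COc1cc(O)c(C=O)c(OC)c1 | starting material
2 | 2,4-dimethoxy-6-[(2-methylbut-3-en-2-yl)oxy]benzaldehyde | COc1cc(OC)c(C=O)c(OC(C)(C)C=C)c1 | intermediate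
3 | ethyl (2E)-4-(2-formyl-3,5-dimethoxyphenoxy)-4-methylpent-2-enoate | CCOC(=O)/C=C/C(C)(C)Oc1cc(OC)cc(OC)c1C=O | intermediate
4 | ethyl 2-[(3R)-5,7-dimethoxy-2,2-dimethyl-4-oxo-3,4-dihydro-2H-chromen-3-yl]acetate | COc1cc2c(c(OC)c1)C(=O)[C@H](CC(=O)OCC)C(C)(C)O2 | intermediate
5 | ethyl 2-[(3R)-5-hydroxy-7-methoxy-2,2-dimethyl-4-oxo-3,4-dihydro-2H-chromen-3-yl]acetate | COc1cc2c(c(O)c1)C(=O)[C@H](CC(=O)OCC)C(C)(C)O2 | intermediate
6 | ethyl 2-[(3R)-5-[(ethoxycarbonyl)oxy]-7-methoxy-2,2-dimethyl-4-oxo-3,4-dihydro-2H-chromen-3-yl]acetate (aryl ethyl carbonate, formed in the flask) | COc1cc2c(c(OC(=O)OCC)c1)C(=O)[C@H](CC(=O)OCC)C(C)(C)O2 | intermediate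
7 | ethyl 2-[(3S)-7-methoxy-2,2-dimethyl-5-oxo-3,5-dihydro-2H-chromen-3-yl]acetate (ortho-quinone methide with a C4=C4a double bond, formed in the flask) | COC1=CC(=O)C2=C[C@H](CC(=O)OCC)C(C)(C)OC2=C1 | intermediate
8 | ethyl 2-[(3R)-5-hydroxy-7-methoxy-2,2-dimethyl-3,4-dihydro-2H-chromen-3-yl]acetate | COc1cc2c(c(O)c1)C[C@H](CC(=O)OCC)C(C)(C)O2 | intermediate
9 | ethyl 2-[(3R)-7-methoxy-5-(methoxymethoxy)-2,2-dimethyl-3,4-dihydro-2H-chromen-3-yl]acetate | COc1cc2c(c(OCOC)c1)C[C@H](CC(=O)OCC)C(C)(C)O2 | intermediate
10 | 2-[(3R)-7-methoxy-5-(methoxymethoxy)-2,2-dimethyl-3,4-dihydro-2H-chromen-3-yl]acetaldehyde | COc1cc2c(c(OCOC)c1)C[C@H](CC=O)C(C)(C)O2 | intermediate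
11 | (3S)-7-methoxy-5-(methoxymethoxy)-2,2-dimethyl-3-(3-methylbut-2-en-1-yl)-3,4-dihydro-2H-chromene | COc1cc2c(c(OCOC)c1)C[C@H](CC=C(C)C)C(C)(C)O2 | intermediate
12 | [(3S)-7-methoxy-5-(methoxymethoxy)-2,2-dimethyl-3-(3-methylbut-2-en-1-yl)-3,4-dihydro-2H-chromen-6-yl]lithium (formed in the flask) | COc1cc2c(c(OCOC)c1[Li])C[C@H](CC=C(C)C)C(C)(C)O2 | intermediate
13 | 1-[(3S)-7-methoxy-5-(methoxymethoxy)-2,2-dimethyl-3-(3-methylbut-2-en-1-yl)-3,4-dihydro-2H-chromen-6-yl]ethan-1-one | COc1cc2c(c(OCOC)c1C(C)=O)C[C@H](CC=C(C)C)C(C)(C)O2 | intermediate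
14 | 2,4-dihydroxybenzaldehyde | O=Cc1ccc(O)cc1O | starting material
15 | 2,4-bis(methoxymethoxy)benzaldehyde | COCOc1ccc(C=O)c(OCOC)c1 | intermediate
16 | (2E)-3-[2,4-bis(methoxymethoxy)phenyl]-1-[(3S)-7-methoxy-5-(methoxymethoxy)-2,2-dimethyl-3-(3-methylbut-2-en-1-yl)-3,4-dihydro-2H-chromen-6-yl]prop-2-en-1-one | COCOc1ccc(/C=C/C(=O)c2c(OC)cc3c(c2OCOC)C[C@H](CC=C(C)C)C(C)(C)O3)c(OCOC)c1 | intermediate
17 | (2E)-3-(2,4-dihydroxyphenyl)-1-[(3S)-5-hydroxy-7-methoxy-2,2-dimethyl-3-(3-methylbut-2-en-1-yl)-3,4-dihydro-2H-chromen-6-yl]prop-2-en-1-one | COc1cc2c(c(O)c1C(=O)/C=C/c1ccc(O)cc1O)C[C@H](CC=C(C)C)C(C)(C)O2 | target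

**Step count.** Total: 12 steps. Longest linear sequence: 11 steps (steps 1–9, 11 and 12); step 10 is a one-step side branch.

**Steps most likely to fail**

Step 3. The carbene may add only sluggishly to the doubly ortho-oxygenated, electron-rich aldehyde, so that catalyst decay outruns formation of the acyl anion equivalent. Facial discrimination at the β-carbon next to the quaternary centre may also be incomplete. The fallback sets out from 3 and closes the same C3–C4 bond with an acyl radical instead of an acyl anion. Hydrogen-atom abstraction from the formyl C–H under (n-Bu4N)4[W10O32] photocatalysis (390 nm, MeCN) should give an acyl radical that cyclises 6-exo-trig onto the enoate. Back hydrogen transfer should then give racemic ethyl 2-(5,7-dimethoxy-2,2-dimethyl-4-oxo-3,4-dihydro-2H-chromen-3-yl)acetate F1. The enantiomers are separated by preparative chromatography on a chiral stationary phase. The unwanted antipode can be racemised with DBU, since C3 is α to the ketone, and recycled. The (3R) enantiomer is 4, where the route is rejoined.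

Step 5. The quinone methide may tautomerise to the 2H-chromene by loss of the C3 proton, which would erase the stereocentre, faster than it takes up hydride. Alternatively, the carbonate may be cleaved before acyl transfer, so that the reduction stops at the benzylic alcohol. The fallback sets out from 5 and replaces the quinone methide pathway by reduction of a C=N bond. Condensation with p-toluenesulfonyl hydrazide (EtOH, 70 °C) should give ethyl 2-[(3S)-5-hydroxy-7-methoxy-2,2-dimethyl-4-[2-(4-methylbenzenesulfonyl)hydrazinylidene]-3,4-dihydro-2H-chromen-3-yl]acetate F2. Treatment with catecholborane (CHCl3, 0 °C) and then NaOAc·3H2O at reflux adds hydride to the C=N bond, after which sulfinate is lost and nitrogen is extruded, so C4 becomes CH2 without a quinone methide or a benzylic cation. The route is rejoined at 8.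

Step 12. Under acid, release of the phenols may be followed by conjugate addition of the freed 5-hydroxy group to the enone (flavanone formation), by closure of the B-ring 2-hydroxy group onto the carbonyl group (flavylium-type cyclisation), or by Markovnikov addition to the prenyl double bond. The fallback sets out from 13 and 14 and comes back at 17; it removes the only acid-labile group before the enone exists and puts allyl ethers on the B ring. Compound 13 is treated with pyridinium p-toluenesulfonate in MeOH (45 °C), which should cleave the MOM ether ortho to the ketone and give 1-[(3S)-5-hydroxy-7-methoxy-2,2-dimethyl-3-(3-methylbut-2-en-1-yl)-3,4-dihydro-2H-chromen-6-yl]ethan-1-one F3. Compound 14 is allylated twice (allyl bromide, K2CO3, DMF) to 2,4-bis(prop-2-en-1-yloxy)benzaldehyde F4. Claisen–Schmidt condensation of F3 with F4 (KOH, EtOH) should give (2E)-3-[2,4-bis(prop-2-en-1-yloxy)phenyl]-1-[(3S)-5-hydroxy-7-methoxy-2,2-dimethyl-3-(3-methylbut-2-en-1-yl)-3,4-dihydro-2H-chromen-6-yl]prop-2-en-1-one F5. Pd(PPh3)4 (cat.) with K2CO3 in MeOH at rt then removes both allyl groups under basic conditions to give 17.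

Further compounds
F1 | step 3 | racemic ethyl 2-(5,7-dimethoxy-2,2-dimethyl-4-oxo-3,4-dihydro-2H-chromen-3-yl)acetate | COc1cc2c(c(OC)c1)C(=O)C(CC(=O)OCC)C(C)(C)O2
F2 | step 5 | ethyl 2-[(3S)-5-hydroxy-7-methoxy-2,2-dimethyl-4-[2-(4-methylbenzenesulfonyl)hydrazinylidene]-3,4-dihydro-2H-chromen-3-yl]acetate | COc1cc2c(c(O)c1)C(=NNS(=O)(=O)c1ccc(C)cc1)[C@H](CC(=O)OCC)C(C)(C)O2
F3 | step 12 | 1-[(3S)-5-hydroxy-7-methoxy-2,2-dimethyl-3-(3-methylbut-2-en-1-yl)-3,4-dihydro-2H-chromen-6-yl]ethan-1-one | COc1cc2c(c(O)c1C(C)=O)C[C@H](CC=C(C)C)C(C)(C)O2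
F4 | step 12 | 2,4-bis(prop-2-en-1-yloxy)benzaldehyde | C=CCOc1ccc(C=O)c(OCC=C)c1
F5 | step 12 | (2E)-3-[2,4-bis(prop-2-en-1-yloxy)phenyl]-1-[(3S)-5-hydroxy-7-methoxy-2,2-dimethyl-3-(3-methylbut-2-en-1-yl)-3,4-dihydro-2H-chromen-6-yl]prop-2-en-1-one | C=CCOc1ccc(/C=C/C(=O)c2c(OC)cc3c(c2O)C[C@H](CC=C(C)C)C(C)(C)O3)c(OCC=C)c1
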